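Late in zeta and theta the readings lie flat out to 3.00 min, within their scatter of 0.5 percentage points, so expect grey and blue to be standing still when you arrive.

| flask | left-handed substrate | right-handed substrate | reagent | free catalyst | remark | time |
|---|---|---|---|---|---|---|
| eta | 1 mM | 1 mM | 1.6 mM | 1 µM | run made earlier |  |
| theta | 4 mM | 4 mM | 1.6 mM | 1 µM | run made earlier |  |
| zeta | 2 mM | 2 mM | 2.4 mM | 1 µM | run made earlier |  |
| grey | 2.0 mM | 2.0 mM | 1.60 mM | 1.0 µM |  | 4.0 min |
| blue | 2.0 mM | 2.0 mM | 1.60 mM | 1.0 µM |  | 8.0 min |

| run | time / min | right-handed substrate / % | left-handed substrate / % |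
|---|---|---|---|
| eta | 0.500 | 28.6 | 21.3 |
| eta | 1.00 | 27.3 | 19.4 |
| eta | 1.33 | 27.7 | 17.6 |
| eta | 2.00 | 26.6 | 17.2 |
| eta | 2.50 | 26.3 | 17.6 |
| eta | 3.00 | 26.9 | 18.4 |
| theta | 0.167 | 43.1 | 38.3 |
| theta | 0.500 | 42.7 | 38.2 |
| theta | 0.833 | 41.6 | 37.7 |
| theta | 1.33 | 41.5 | 37.9 |
| theta | 2.00 | 43.2 | 38.0 |
| theta | 2.50 | 42.6 | 38.2 |
| theta | 3.00 | 41.8 | 37.8 |
| zeta | 0.667 | 26.7 | 19.6 |
| zeta | 1.33 | 27.0 | 20.1 |
| zeta | 2.00 | 27.9 | 18.9 |
| zeta | 2.50 | 26.5 | 20.3 |
| zeta | 3.00 | 27.8 | 20.1 |

(standard deviation of a reading: 0.5 percentage points)

- free catalyst is single-handed; left-handed substrate and right-handed substrate are mirror images of each other, charged as a racemate, each of them at the stated concentration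
- an excess is below zero if the other one leads

- which one finishes higher in excess of right-handed substrate over left-handed substrate among what is left of the two ("neither" within 2 percentage points) (grey / blue / neither)
- excess of right-handed substrate over left-handed substrate among what is left of the two at the end, grey
- excess of right-handed substrate over left-handed substrate among what is left of the two at the end, blue

Count the flask in lifetimes of the substrate pair, n = ln(charged / left), and read the excess of right-handed substrate won per lifetime, g, a way of writing the selectivity factor. The mean plateau of zeta gives 0.208 and that of theta 0.247, so use their mean, 0.228.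

Theta lost 1.57 mM of the pair against 1.6 mM of reagent, so count one reagent per substrate. By that count, using up the reagent in grey and blue would leave 60.0% of the pair, which is 0.511 lifetimes. My reckoning for both flasks is an excess of 11.7%. Don't wait for more, and don't touch the reagent charge: this reckoning takes n from it.

The forecast says neither, with 12% for grey and 12% for blue, since “the reagent runs out first”.

Grey and blue both finish at 10.9%, so the answer is neither. Each stands with 6.7% of its reagent unused and 37.3% of the pair reacted. That is 0.467 lifetimes, and g gives 10.6%, so stopping short of the reagent count moves the reckoning by 0.99 points.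

    reagent + free catalyst + right-handed substrate → free catalyst + right-handed product (k = 4.30 × 10⁷ M⁻² s⁻¹)
    free catalyst → spent catalyst B (k = 0.0420 s⁻¹)
    reagent + free catalyst + left-handed substrate → free catalyst + left-handed product (k = 6.90 × 10⁷ M⁻² s⁻¹)
    left-handed product ⇌ right-handed product (k = 0.0370 s⁻¹)
    2 free catalyst → spent catalyst A (k = 19000 M⁻¹ s⁻¹)

Take grey with 0.96 mM of reagent. The count leaves 76.0% of the pair, and g gives 6.26%. That flask gives 6.08%.

The runs come from a simulation from invented constants; the scatter is artificial.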